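**Retrosynthetic overview**
1. Target ⇐ kinetic O-methyl ketalisation at C6 and methyl ester formation of the 6-hydroxy-1,2-dioxine acetic acid (a peroxy hemiketal).
2. Dioxinol acid ⇐ ring expansion of a (4R)-4-[(Z)-3-oxoalkenyl]oxetan-2-one with H2O2: the perhydrate OOH alkylates lactone C4 with inversion, which closes the peroxide ring, sets C3 and frees the CH2CO2H arm.
3. β-Lactone ⇐ catalytic asymmetric ketene–aldehyde lactonisation of (Z)-4-oxoicos-2-enal ⇐ oxidative opening of 2-hexadecylfuran.
4. 2-Hexadecylfuran ⇐ 2-allylfuran + 1-bromoheptane + 1,6-dibromohexane by two sp3–sp3 couplings.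
5. Ring order: furan (bought, opened in step 3), oxetan-2-one (step 4), 1,2-dioxine by ring expansion (step 5).

Assumption 1: the SMILES is read as methyl 2-[(3S,6R)-6-hexadecyl-6-methoxy-3,6-dihydro-1,2-dioxin-3-yl]acetate, with OMe trans to the C3 acetate arm.
Assumption 2: the sense of induction in step 4 is taken as quinine-type catalyst → 4R (alkenyl ranks above ring CH2); if it proves opposite, the quinidine-derived pseudo-enantiomer is used.

Step 1
Reactants: 1 1-bromoheptane; 2 1,6-dibromohexane
Product: 4 1-bromotridecane, via heptylmagnesium bromide 3 (not isolated)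
Conditions: Mg, THF, 40 °C; then added to 2 (3 equiv), Li2CuCl4 (3 mol%), THF, −10 °C → rt
Reagents that add atoms: none
Why: Copper-catalysed (Kochi-type) Grignard–alkyl bromide cross-coupling; the threefold excess of 2 holds it at mono-substitution and the surplus dibromide is distilled off.

Step 2
Reactants: 5 2-allylfuran; 4 1-bromotridecane
Product: 7 2-hexadecylfuran, via B-alkyl-9-BBN adduct 6 (not isolated)
Conditions: 9-BBN (1.1 equiv), THF, 0 °C → rt; then 4, Pd(OAc)2 (4 mol%), PCy3 (8 mol%), K3PO4·H2O, THF, rt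
Reagents that add atoms: none
Why: Anti-Markovnikov hydroboration of the terminal alkene followed by alkyl–alkyl Suzuki–Miyaura coupling of the B-alkyl-9-BBN with the primary bromide, which the furan tolerates.

Step 3
Reactants: 7 2-hexadecylfuran
Product: 8 (2Z)-4-oxoicos-2-enal
Conditions: dimethyldioxirane (1.05 equiv, ~0.07 M in acetone), acetone, −78 → −20 °C; evaporated cold, used crude
Reagents that add atoms: dimethyldioxirane, CC1(C)OO1
Why: Dioxirane epoxidation of the furan and spontaneous opening of the epoxide (oxidative furan ring opening) gives the cis-enedicarbonyl, the Z geometry being inherited from the ring.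

Step 4
Reactants: 8 (2Z)-4-oxoicos-2-enal; 9 acetyl chloride
Product: 11 (4R)-4-[(1Z)-3-oxononadec-1-en-1-yl]oxetan-2-one, via ketene 10 (not isolated)
Conditions: 9 (2.5 equiv, slow addition), iPr2NEt (2.5 equiv), O-trimethylsilylquinine (10 mol%), LiClO4 (0.5 equiv), CH2Cl2/Et2O, −78 °C
Reagents that add atoms: none
Why: Cinchona-alkaloid/LiClO4-catalysed acyl halide–aldehyde cyclocondensation (Wynberg/Nelson-type formal [2+2], a stepwise aldol–lactonisation of the alkaloid-bound acylammonium enolate) occurs at the aldehyde, far more electrophilic than the enone ketone, and the alkaloid shields one aldehyde face to set C4 as R; −78 °C preserves the Z-alkene.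

Step 5
Reactants: 11 (4R)-4-[(1Z)-3-oxononadec-1-en-1-yl]oxetan-2-one
Product: 13 2-[(3S)-6-hexadecyl-6-hydroxy-3,6-dihydro-1,2-dioxin-3-yl]acetic acid (both C6 hemiketal epimers), via ketone perhydrate 12 (not isolated)
Conditions: anhydrous H2O2 (~2 M in Et2O, 8 equiv), Sc(OTf)3 (5 mol%), Et2O, −20 → 0 °C, dark
Reagents that add atoms: hydrogen peroxide, OO
Why: Proposed new method: H2O2 adds reversibly to the enone carbonyl (Sc(OTf)3-catalysed perhydrate formation) and the tethered OOH, an α-effect nucleophile held by the Z-alkene over C4 of the Sc-activated lactone, displaces the carboxylate by 6-exo-tet SN2 along an axis perpendicular to the alkene plane (allylic assistance that the in-plane five-ring closure by the hemiketal OH or the ketone O lacks), so the oxetan-2-one is enlarged to the 1,2-dioxine with inversion (4R → 3S) and the CH2CO2H arm is released; direct attack of H2O2 at C4 followed by hemiketalisation gives the same product with the same inversion, and the closest known reactions are alkyl–oxygen cleavage of β-lactones by neutral O-nucleophiles, Lewis-acid ring expansion of β-lactones by pendant ether or ketone oxygens to tetrahydrofurans, and intramolecular opening of oxetanes by hydroperoxides.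

Step 6
Reactants: 13 2-[(3S)-6-hexadecyl-6-hydroxy-3,6-dihydro-1,2-dioxin-3-yl]acetic acid
Product: 15 methyl 2-[(3S,6R)-6-hexadecyl-6-methoxy-3,6-dihydro-1,2-dioxin-3-yl]acetate, via 6-methoxy acid 14 (not isolated)
Conditions: MeOH (10 equiv), CSA (5 mol%), 4 Å MS, CH2Cl2, −30 → 0 °C; then TMSCHN2 (2 M in hexanes, 1.6 equiv), 0 °C
Reagents that add atoms: methanol, CO; (trimethylsilyl)diazomethane, C[Si](C)(C)C=[N+]=[N-]
Why: Acid-catalysed hemiketal-to-ketal exchange through the planar 1,2-dioxin-6-ylium (peroxycarbenium) ion under kinetic control, where methanol is expected to add anti to the C3 arm because its free CO2H shields the syn face by 1,4-participation, giving the 6R (trans) ketal; TMSCHN2 then quenches the acid and esterifies the carboxyl group (diazoalkane esterification) without touching C6, and the minor 6S epimer is removed by chromatography.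

**Compound list**
1 | 1-bromoheptane | CCCCCCCBr | starting material
2 | 1,6-dibromohexane | BrCCCCCCBr | starting material
3 | heptylmagnesium bromide | CCCCCCC[Mg]Br | intermediate
4 | 1-bromotridecane | CCCCCCCCCCCCCBr | intermediate
5 | 2-allylfuran (2-(prop-2-en-1-yl)furan) | C=CCc1ccco1 | starting material
6 | 9-[3-(furan-2-yl)propyl]-9-borabicyclo[3.3.1]nonane | B1(CCCc2ccco2)C3CCCC1CCC3 | intermediate
7 | 2-hexadecylfuran | CCCCCCCCCCCCCCCCc1ccco1 | intermediate
8 | (2Z)-4-oxoicos-2-enal | CCCCCCCCCCCCCCCCC(=O)/C=C\C=O | intermediate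
9 | acetyl chloride | CC(Cl)=O | starting material
10 | ketene | C=C=O | intermediate
11 | (4R)-4-[(1Z)-3-oxononadec-1-en-1-yl]oxetan-2-one | O=C1C[C@H](/C=C\C(=O)CCCCCCCCCCCCCCCC)O1 | intermediate
12 | (4R)-4-[(1Z)-3-hydroperoxy-3-hydroxynonadec-1-en-1-yl]oxetan-2-one (perhydrate, new carbinol centre undefined) | O=C1C[C@H](/C=C\C(O)(OO)CCCCCCCCCCCCCCCC)O1 | intermediate
13 | 2-[(3S)-6-hexadecyl-6-hydroxy-3,6-dihydro-1,2-dioxin-3-yl]acetic acid (C6 epimers, equilibrating) | CCCCCCCCCCCCCCCCC1(O)C=C[C@H](CC(=O)O)OO1 | intermediate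
14 | 2-[(3S,6R)-6-hexadecyl-6-methoxy-3,6-dihydro-1,2-dioxin-3-yl]acetic acid | CCCCCCCCCCCCCCCC[C@]1(OC)C=C[C@H](CC(=O)O)OO1 | intermediate
15 | methyl 2-[(3S,6R)-6-hexadecyl-6-methoxy-3,6-dihydro-1,2-dioxin-3-yl]acetate | CCCCCCCCCCCCCCCC[C@]1(OC)C=C[C@H](CC(=O)OC)OO1 | target

**Step count:** 6 steps in total. Longest linear sequence: 6 (1 → 4 → 7 → 8 → 11 → 13 → 15).

**Three steps most likely to fail**

Step 4 (asymmetric lactone formation on the Z-oxoenal). The aldehyde is conjugated and Michael-prone, the amine catalysts may isomerise Z to E, and the ammonium enolate could add to the enone instead. The fallback sets out from 8 and comes back at 11, replacing the catalytic cyclocondensation by an auxiliary aldol and a separate lactonisation. A trace of I2 in CH2Cl2 isomerises 8 to (2E)-4-oxoicos-2-enal F1. A TiCl4/iPr2NEt acetate aldol with the N-acetyl derivative of (4S)-4-isopropyl-1,3-thiazolidine-2-thione (made from 9; auxiliary antipode chosen to give the 3R adduct) gives 1-[(4S)-4-isopropyl-2-thioxo-1,3-thiazolidin-3-yl]-(3R,4E)-3-hydroxydocos-4-ene-1,6-dione F2. LiOH in THF/H2O at 0 °C cleaves the auxiliary to (3R,4E)-3-hydroxy-6-oxodocos-4-enoic acid F3. PhSO2Cl/pyridine (carboxyl activation, retention at the carbinol) closes (4R)-4-[(1E)-3-oxononadec-1-en-1-yl]oxetan-2-one F4. Irradiation at 350 nm in MeCN isomerises the enone; the Z isomer 11 is separated and the E isomer recycled.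

Step 5 (proposed ring expansion). Possible failures are five-ring closure by the ketone or hemiketal oxygen followed by aromatisation to a furan, perhydrolysis at the acyl carbon, and partial SN1 erosion at C4. The fallback sets out from 7 and comes back at 15, using established reaction classes only. Rh2(OAc)4-catalysed reaction of 7 with methyl diazoacetate (cyclopropanation and ring opening) gives methyl (2E,4Z)-6-oxodocosa-2,4-dienoate F5. Urea–H2O2 with Sc(OTf)3 in MeOH gives racemic methyl (2E,4Z)-6-hydroperoxy-6-methoxydocosa-2,4-dienoate F6. Et2NH in CF3CH2OH at 0 °C (short contact, to avoid base-induced peroxide cleavage) closes the ring by intramolecular peroxy-Michael addition, giving the racemic trans ketal F7 and the racemic cis ketal F8, which are separated on silica. Preparative chiral-phase HPLC of F7 gives 15.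

Step 6 (C6 configuration). The kinetic trans preference is a reasoned expectation, not a precedent; the known thermodynamic outcome for this ring system is a mixture of both C6 epimers. The fallback sets out from 13 and comes back at 15, replacing kinetic control by equilibration, separation and recycling. TMSCHN2 first gives methyl 2-[(3S)-6-hexadecyl-6-hydroxy-3,6-dihydro-1,2-dioxin-3-yl]acetate F9. MeOH with catalytic TsOH at rt (the classical end game for this compound class) gives 15 together with methyl 2-[(3S,6S)-6-hexadecyl-6-methoxy-3,6-dihydro-1,2-dioxin-3-yl]acetate F10. The two are separated by chromatography and F10 is returned to the same equilibration.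

**Further compounds**
F1 | step 4 | (2E)-4-oxoicos-2-enal | CCCCCCCCCCCCCCCCC(=O)/C=C/C=O
F2 | step 4 | 1-[(4S)-4-isopropyl-2-thioxo-1,3-thiazolidin-3-yl]-(3R,4E)-3-hydroxydocos-4-ene-1,6-dione | CC(C)[C@H]1CSC(=S)N1C(=O)C[C@@H](O)/C=C/C(=O)CCCCCCCCCCCCCCCC
F3 | step 4 | (3R,4E)-3-hydroxy-6-oxodocos-4-enoic acid | OC(=O)C[C@@H](O)/C=C/C(=O)CCCCCCCCCCCCCCCC
F4 | step 4 | (4R)-4-[(1E)-3-oxononadec-1-en-1-yl]oxetan-2-one | O=C1C[C@H](/C=C/C(=O)CCCCCCCCCCCCCCCC)O1
F5 | step 5 | methyl (2E,4Z)-6-oxodocosa-2,4-dienoate | CCCCCCCCCCCCCCCCC(=O)/C=C\C=C\C(=O)OC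
F6 | step 5 | methyl (2E,4Z)-6-hydroperoxy-6-methoxydocosa-2,4-dienoate (racemic) | CCCCCCCCCCCCCCCCC(OC)(OO)/C=C\C=C\C(=O)OC
F7 | step 5 | racemic trans ketal: 15 with its (3R,6S) enantiomer | CCCCCCCCCCCCCCCC[C@]1(OC)C=C[C@H](CC(=O)OC)OO1.CCCCCCCCCCCCCCCC[C@@]1(OC)C=C[C@@H](CC(=O)OC)OO1
F8 | step 5 | racemic cis ketal: (3S,6S) and (3R,6R) epimers of 15 | CCCCCCCCCCCCCCCC[C@@]1(OC)C=C[C@H](CC(=O)OC)OO1.CCCCCCCCCCCCCCCC[C@]1(OC)C=C[C@@H](CC(=O)OC)OO1
F9 | step 6 | methyl 2-[(3S)-6-hexadecyl-6-hydroxy-3,6-dihydro-1,2-dioxin-3-yl]acetate (C6 epimers, equilibrating) | CCCCCCCCCCCCCCCCC1(O)C=C[C@H](CC(=O)OC)OO1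
F10 | step 6 | methyl 2-[(3S,6S)-6-hexadecyl-6-methoxy-3,6-dihydro-1,2-dioxin-3-yl]acetate | CCCCCCCCCCCCCCCC[C@@]1(OC)C=C[C@H](CC(=O)OC)OO1
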